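A direct plan would start from 1,2,3,5-tetramethoxybenzene A1 and acylate it with AcCl/AlCl3, letting the same AlCl3 cleave one ortho methyl ether to give 2'-hydroxy-3',4',6'-trimethoxyacetophenone A2 in one flask.
It would then close ring C with DMF dimethyl acetal and acid to give 5,7,8-trimethoxychromone A3 and attach ring B by zincation of C2–H with (tmp)ZnCl·LiCl and Negishi coupling with 1-bromo-2,3-dimethoxybenzene A4 to give 2',3',5,7,8-pentamethoxyflavone A5 and finish by cleaving the 5-OMe group with BCl3.
Its weakest steps would be:
(a) the one-flask acylation and ether cleavage that leads from A1 to A2, because which ortho methoxy group is lost (2' or 6') would rest only on a chelation bias, and a wrong or double cleavage could not be repaired;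
(b) the C–H zincation of A3 and its cross-coupling with A4, because the site of metalation (C2 or C3) would depend on base and additives, the metalated enone could ring-open, and the bromide is ortho-substituted and electron-rich, all on an advanced chromone;
(c) the final demethylation of A5, because one of five methyl ethers would have to be broken on the most precious material although the 7,8- and 2',3'-dimethoxy pairs also bind boron.
The plan would make five methyl ethers in order to destroy one; it has no stereocentre and no ring closure at risk, and its last two steps are the ones least welcome late.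

**Plan of the new route**
The retrosynthesis cuts ring A, not ring C: first C4a–C5 (Claisen), then C8–C8a (vinylic substitution).
This leads back to a pyranone that already holds rings C and B, 2-(2,3-dimethoxyphenyl)-6-(methanesulfonyl)-4H-pyran-4-one, and to methyl (E)-3,4-dimethoxybut-2-enoate, which supplies C5–C8.
Feature used: in ring A, O5–C5–C4a–C4=O is the enol of a 1,3-diketone, and C8a is both the ether carbon of ring C and the β-carbon of its enone; C6–H, C7–OMe and C8–OMe are exactly a 3,4-dimethoxybut-2-enoate whose ester carbon becomes C5–OH.
Order of rings: B is bought, C is made from a 1,3-diketone, A is made last in one flask and appears directly as the target.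
No methyl ether is ever cleaved (the 5-OH is born free), no C–H bond of a chromone is metalated, and no cross-coupling is needed because ring B enters as an acid chloride.

Key step: step 4

Remark: ketone 1 is taken as purchasable; otherwise it is one step from acetone, CS2 and MeI.

Step 1
Reactants: 1 4,4-bis(methylsulfanyl)but-3-en-2-one; 2 2,3-dimethoxybenzoyl chloride
Product: 5 2-(2,3-dimethoxyphenyl)-6-(methylsulfanyl)-4H-pyran-4-one, via lithium enolate 3 (not isolated), via diketone 4 (not isolated)
Conditions: LiN(SiMe3)2 (2.2 equiv), THF, −78 °C; 2, −78 → 0 °C; 1 M HCl; then TsOH·H2O (10 mol%), toluene, 110 °C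
Reagents that add atoms: none
Why: Claisen-type C-acylation of the α'-lithium enolate of the oxoketene dithioacetal (the second equivalent of base takes up the acidic diketone), then acid-catalysed 6-endo addition–elimination of the diketone enol oxygen at the bis(methylsulfanyl) carbon with loss of MeSH, the pyranone counterpart of the 2-(methylsulfanyl)chromone synthesis; no stereocentre is formed.

Step 2
Reactants: 5 2-(2,3-dimethoxyphenyl)-6-(methylsulfanyl)-4H-pyran-4-one
Product: 6 2-(2,3-dimethoxyphenyl)-6-(methanesulfonyl)-4H-pyran-4-one
Conditions: mCPBA (2.2 equiv), CH2Cl2, 0 °C → rt; aq. Na2SO3/NaHCO3 wash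
Reagents that add atoms: 3-chloroperbenzoic acid O=C(OO)c1cccc(Cl)c1
Why: Peracid oxidation of the sulfide to the sulfone; the electron-poor pyranone double bonds and the aryl ethers should not be attacked, and the sulfone makes C6 a vinylogous sulfonyl ester ready for addition–elimination; no stereocentre is formed.

Step 3
Reactants: 7 methyl 4-methoxy-3-oxobutanoate
Product: 8 methyl (2E)-3,4-dimethoxybut-2-enoate
Conditions: HC(OMe)3 (1.5 equiv), H2SO4 (cat.), MeOH, rt; then TsOH (cat.), 130 °C, MeOH distilled off
Reagents that add atoms: trimethyl orthoformate COC(OC)OC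
Why: Acid-catalysed ketalisation of the ketone by the orthoformate and thermal loss of methanol toward the ester should give the conjugated enol ether, as with 4-chloroacetoacetates; the (E) isomer (OMe anti to CO2Me) is the thermodynamic one, and the geometry is not carried into the target.

Step 4
Reactants: 6 2-(2,3-dimethoxyphenyl)-6-(methanesulfonyl)-4H-pyran-4-one; 8 methyl (2E)-3,4-dimethoxybut-2-enoate
Product: 11 5-hydroxy-2',3',7,8-tetramethoxyflavone, via lithium dienolate 9 (not isolated), via coupled butenoate 10 (not isolated)
Conditions: 8 (2.2 equiv), LiN(iPr)2 (2.2 equiv), THF, −78 °C; add 6, −78 → 0 °C; then 60 °C; 1 M HCl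
Reagents that add atoms: none
Why: Proposed new method: the γ-carbon of dienolate 9 should add to C6 of sulfone 6 (the enone β-carbon that carries the nucleofuge) and methanesulfinate should leave, giving 10, whose doubly vinylogous C–H between the pyranone and the methoxyacrylate is removed by the second equivalent of 9; the resulting anion is delocalised onto the neighbouring ring carbon (C5 in the numbering of 6, the future C4a), which attacks the ester carbonyl, methoxide leaves and the 1,3-diketone tautomerises to the chelated phenol, so ring A is born aromatic with the 5-OH free and without an oxidant. The closest known reaction types are the displacement of 2-sulfonyl groups of chromones and of methylsulfanyl groups of oxoketene dithioacetals by carbanions, the Michael–Dieckmann annulation and the Claisen aromatisation of polyketide-type pyranone esters, merged here on a 4-pyranone. Ring A closes by C–C bond formation at C4a–C5 in a six-membered, exo-trig Claisen (Dieckmann-type) mode; O-acylation would need an eight-membered ring and attack by the exocyclic carbon of the anion a four-membered ring, so neither should compete. The only stereocentre formed (C8 in 10) is racemic and is erased on deprotonation, and the double-bond geometry of 10 is free to equilibrate in the anion. The selectivities needed are γ- over α-attack of 9 (the γ-carbon is the enol-ether terminus and the unhindered end of the extended enolate, as in γ-aldol reactions of 3-alkoxycrotonate dienolates) and C6 over C2 of 6 (only C6 carries a leaving group, and C2 is shielded by the ortho-substituted aryl group).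

**Compound list**
1 | 4,4-bis(methylsulfanyl)but-3-en-2-one | CC(=O)C=C(SC)SC | starting material
2 | 2,3-dimethoxybenzoyl chloride | COc1cccc(C(=O)Cl)c1OC | starting material
3 | lithium 4,4-bis(methylsulfanyl)buta-1,3-dien-2-olate | C=C(O[Li])C=C(SC)SC | intermediate (not isolated)
4 | 1-(2,3-dimethoxyphenyl)-5,5-bis(methylsulfanyl)pent-4-ene-1,3-dione | COc1cccc(C(=O)CC(=O)C=C(SC)SC)c1OC | intermediate (not isolated)
5 | 2-(2,3-dimethoxyphenyl)-6-(methylsulfanyl)-4H-pyran-4-one | COc1cccc(-c2cc(=O)cc(SC)o2)c1OC | intermediate
6 | 2-(2,3-dimethoxyphenyl)-6-(methanesulfonyl)-4H-pyran-4-one | COc1cccc(-c2cc(=O)cc(S(C)(=O)=O)o2)c1OC | intermediate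
7 | methyl 4-methoxy-3-oxobutanoate | COCC(=O)CC(=O)OC | starting material
8 | methyl (2E)-3,4-dimethoxybut-2-enoate | COC/C(OC)=C\C(=O)OC | intermediate
9 | lithium 1,3,4-trimethoxybuta-1,3-dien-1-olate | COC=C(OC)C=C(OC)O[Li] | intermediate (not isolated)
10 | methyl (2E)-4-[6-(2,3-dimethoxyphenyl)-4-oxo-4H-pyran-2-yl]-3,4-dimethoxybut-2-enoate (racemic) | COC(=O)/C=C(OC)\C(OC)c1cc(=O)cc(-c2cccc(OC)c2OC)o1 | intermediate (not isolated)
11 | 2-(2,3-dimethoxyphenyl)-5-hydroxy-7,8-dimethoxy-4H-chromen-4-one (5-hydroxy-2',3',7,8-tetramethoxyflavone) | COc1cccc(-c2cc(=O)c3c(O)cc(OC)c(OC)c3o2)c1OC | target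

Total step count: 4. Longest linear sequence: 3 (steps 1, 2 and 4); step 3 supplies the second fragment.

**Steps most likely to fail**

Step 4 (Proposed new method). The dienolate may attack through its α-carbon instead of its γ-carbon in the substitution, or the delocalised anion of 10 may stall before the Claisen closure. The fallback sets out from sulfone 6 and keto ester 7 and comes back at 11. The 1,3-dianion of 7 (NaH, then n-BuLi, THF, 0 °C), which can react only at its terminal carbon, would displace the sulfonyl group to give methyl 4-[6-(2,3-dimethoxyphenyl)-4-oxo-4H-pyran-2-yl]-4-methoxy-3-oxobutanoate F1. HC(OMe)3/TsOH would convert F1 into enol ether 10 (the isomer with the double bond toward the pyranone would serve equally). LiOH in THF/H2O would give (2E)-4-[6-(2,3-dimethoxyphenyl)-4-oxo-4H-pyran-2-yl]-3,4-dimethoxybut-2-enoic acid F2. Ac2O/NaOAc at 120 °C would then close ring A without an anion, through the mixed anhydride, the dienylketene and its 6π-electrocyclisation onto the neighbouring ring carbon of the pyranone (the phenol annulation known from Stobbe half-esters), to give 5-acetoxy-2',3',7,8-tetramethoxyflavone F3. K2CO3/MeOH would remove the acetate to give 11.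

Step 1. O-acylation or double acylation of the enolate, or incomplete ring closure of the diketone, may occur. The fallback sets out from 2',3'-dimethoxyacetophenone F4 and comes back at 5. Claisen condensation with ethyl acetate (NaH, THF) would give 1-(2,3-dimethoxyphenyl)butane-1,3-dione F5. Its 1,3-dianion (LiN(iPr)2, 2.2 equiv) would be trapped at the terminal carbon with CS2, and the dithio acid would close on acidification to 6-(2,3-dimethoxyphenyl)-4-hydroxy-2H-pyran-2-thione F6, the sulfur counterpart of the carboxylation route to 4-hydroxy-2-pyranones. S-Methylation (MeI, K2CO3, acetone) would give 5.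

Step 3. Methanol may be lost from the intermediate ketal toward C4, giving the deconjugated enol ether, or enol ether formation may be incomplete. The fallback sets out from methyl (2E)-4-chloro-3-methoxybut-2-enoate F7 and comes back at 8: the allylic chloride would be displaced with NaOMe in MeOH (0 °C → rt), so the enol ether is already in place and only the C4–O bond is made.

**Further compounds**
F1 | step 4 | methyl 4-[6-(2,3-dimethoxyphenyl)-4-oxo-4H-pyran-2-yl]-4-methoxy-3-oxobutanoate (racemic) | COC(=O)CC(=O)C(OC)c1cc(=O)cc(-c2cccc(OC)c2OC)o1
F2 | step 4 | (2E)-4-[6-(2,3-dimethoxyphenyl)-4-oxo-4H-pyran-2-yl]-3,4-dimethoxybut-2-enoic acid (racemic) | OC(=O)/C=C(OC)\C(OC)c1cc(=O)cc(-c2cccc(OC)c2OC)o1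
F3 | step 4 | 2-(2,3-dimethoxyphenyl)-7,8-dimethoxy-4-oxo-4H-chromen-5-yl acetate (5-acetoxy-2',3',7,8-tetramethoxyflavone) | CC(=O)Oc1cc(OC)c(OC)c2oc(-c3cccc(OC)c3OC)cc(=O)c12
F4 | step 1 | 1-(2,3-dimethoxyphenyl)ethan-1-one (2',3'-dimethoxyacetophenone) | CC(=O)c1cccc(OC)c1OC
F5 | step 1 | 1-(2,3-dimethoxyphenyl)butane-1,3-dione | CC(=O)CC(=O)c1cccc(OC)c1OC
F6 | step 1 | 6-(2,3-dimethoxyphenyl)-4-hydroxy-2H-pyran-2-thione | COc1cccc(-c2cc(O)cc(=S)o2)c1OC
F7 | step 3 | methyl (2E)-4-chloro-3-methoxybut-2-enoate | COC(=O)/C=C(OC)\CCl
A1 | direct plan | 1,2,3,5-tetramethoxybenzene | COc1cc(OC)c(OC)c(OC)c1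
A2 | direct plan | 1-(2-hydroxy-3,4,6-trimethoxyphenyl)ethan-1-one (2'-hydroxy-3',4',6'-trimethoxyacetophenone) | CC(=O)c1c(OC)cc(OC)c(OC)c1O
A3 | direct plan | 5,7,8-trimethoxy-4H-chromen-4-one (5,7,8-trimethoxychromone) | COc1cc(OC)c2c(=O)ccoc2c1OC
A4 | direct plan | 1-bromo-2,3-dimethoxybenzene | COc1cccc(Br)c1OC
A5 | direct plan | 2-(2,3-dimethoxyphenyl)-5,7,8-trimethoxy-4H-chromen-4-one (2',3',5,7,8-pentamethoxyflavone) | COc1cccc(-c2cc(=O)c3c(OC)cc(OC)c(OC)c3o2)c1OC
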